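**Retrosynthetic overview**
- Target 41 comes from Mitsunobu coumaroylation of the C15 allylic alcohol 39. Its C7 acrylate comes from a C7–CH2CO2Me group (Mannich methylenation), which the C8 ketone of 25 places at C7 before C8 is reduced to CH2.
- Ketone 25 comes from the trans-decalin keto ester 19. The C3 ketone/C4 ester pair is turned into the C3=C4 alkene and C15–OH (enol triflate, formate reduction, iBu2AlH).
- 19 comes from the acyclic β-keto ester 17 by oxidative radical bicyclisation. The feature used: C4 is the α-carbon of a β-keto ester (between ketone C3 and ester carbon C15), and the (E)-C5=C10 alkene carrying methyl C14 lies in a chain that ends in the C8(Cl)=C9 alkene. Bond C4–C5 closes ring A first, then bond C9–C10 closes ring B, and the chlorine unmasks the C8 ketone.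
- 17 comes from γ-alkylation of the auxiliary acetoacetate 15 with the (E)-allylic bromide 11 (Johnson–Claisen, Wittig, reduction, bromination).

Key step: step 8

Numbering used below (eudesmane): C1–C4 with C5 and C10 form ring A, C5–C10 form ring B, C14 is the methyl on C10, C15 is on C4, C11–C13 are on C7; β is the face of C14; "octalin" and "decalin" locants follow this numbering.

Remark on the auxiliary: by the π-stacking model of the chelated 8-phenylmenthyl β-keto ester enolate, the 5α-H,10β-methyl series of the target requires the (1S,2R,5S)-(+)-enantiomer of 8-phenylmenthol (taken as purchasable); the (1R,2S,5R) antipode would lead to the enantiomeric decalin.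

**Route**

Step 1
Reactants: 1 2-chloroprop-2-en-1-ol; 2 triethyl orthoacetate
Product: 5 ethyl 4-chloropent-4-enoate, via mixed orthoester 3 (not isolated), via ketene acetal 4 (not isolated)
Conditions: EtCO2H (cat.), neat, 140 °C, EtOH distilled off
Reagents that add atoms: none
Why: Johnson–Claisen rearrangement: acid-catalysed alcohol exchange and loss of ethanol give the ketene acetal, whose [3,3]-sigmatropic shift joins the acetate carbon to the CH2 terminus of the allyl unit and leaves the 2-chlorovinyl group intact.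

Step 2
Reactants: 5 ethyl 4-chloropent-4-enoate
Product: 7 4-chloropent-4-enal, via aluminium hemiacetal 6 (not isolated)
Conditions: iBu2AlH (1.05 equiv), CH2Cl2, −78 °C; aq. KNaC4H4O6; used as a solution
Reagents that add atoms: none
Why: Partial ester reduction: the tetrahedral aluminium hemiacetal is stable at −78 °C and releases the aldehyde only on aqueous work-up, so over-reduction should be avoided.

Step 3
Reactants: 7 4-chloropent-4-enal; 8 ethyl 2-(triphenylphosphoranylidene)propanoate
Product: 9 ethyl (2E)-6-chloro-2-methylhepta-2,6-dienoate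
Conditions: CH2Cl2, rt
Reagents that add atoms: none
Why: Wittig olefination with a stabilised α-methyl ylide, which should give the (E)-trisubstituted enoate (chain trans to the ester) and thereby fix the C5=C10 geometry needed for the trans ring fusion.

Step 4
Reactants: 9 ethyl (2E)-6-chloro-2-methylhepta-2,6-dienoate
Product: 10 (2E)-6-chloro-2-methylhepta-2,6-dien-1-ol
Conditions: iBu2AlH (2.2 equiv), CH2Cl2, −78 → 0 °C; aq. KNaC4H4O6
Reagents that add atoms: none
Why: 1,2-Reduction of an enoate by iBu2AlH gives the allylic alcohol without touching the vinyl chloride or the alkene geometry.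

Step 5
Reactants: 10 (2E)-6-chloro-2-methylhepta-2,6-dien-1-ol
Product: 11 (2E)-1-bromo-6-chloro-2-methylhepta-2,6-diene
Conditions: PBr3 (0.4 equiv), Et2O, 0 °C
Reagents that add atoms: phosphorus tribromide, BrP(Br)Br
Why: Bromination of a primary allylic alcohol through its phosphite ester proceeds by SN2 displacement at 0 °C, so the (E)-geometry should be kept and no allylic transposition is expected.

Step 6
Reactants: 12 (+)-8-phenylmenthol; 13 2,2,6-trimethyl-4H-1,3-dioxin-4-one
Product: 15 (1S,2R,5S)-5-methyl-2-(2-phenylpropan-2-yl)cyclohexyl 3-oxobutanoate, via acetylketene 14 (not isolated)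
Conditions: xylene, 140 °C, acetone distilled off
Reagents that add atoms: none
Why: Acetoacetylation: thermal retro-[4+2] fragmentation of the dioxinone releases acetylketene, which acylates even this hindered secondary alcohol under neutral conditions.

Step 7
Reactants: 15 (1S,2R,5S)-5-methyl-2-(2-phenylpropan-2-yl)cyclohexyl 3-oxobutanoate; 11 (2E)-1-bromo-6-chloro-2-methylhepta-2,6-diene
Product: 17 (1S,2R,5S)-5-methyl-2-(2-phenylpropan-2-yl)cyclohexyl (6E)-10-chloro-6-methyl-3-oxoundeca-6,10-dienoate, via dilithio dianion 16 (not isolated)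
Conditions: LiN(iPr)2 (2.1 equiv), THF, 0 °C; then 11, 0 °C → rt; aq. HCl
Reagents that add atoms: none
Why: γ-Alkylation of an acetoacetate dianion: the terminal carbanion is the more nucleophilic site and displaces the primary allylic bromide by SN2, which assembles the complete cyclisation chain C15–C4–C3–C2–C1–C10=C5–C6–C7–C8(Cl)=C9.

Step 8
Reactants: 17 (1S,2R,5S)-5-methyl-2-(2-phenylpropan-2-yl)cyclohexyl (6E)-10-chloro-6-methyl-3-oxoundeca-6,10-dienoate
Product: 19 (+)-8-phenylmenthyl (4α,5α,10β)-10-methyl-3,8-dioxo-trans-decalin-4-carboxylate, via chloro acetate 18 (not isolated)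
Conditions: Mn(OAc)3·2H2O (2.2 equiv), Cu(OAc)2·H2O (0.2 equiv), Yb(OTf)3 (1 equiv), CF3CH2OH–AcOH (4:1), degassed, 0 °C → rt
Reagents that add atoms: manganese triacetate dihydrate, CC(=O)[O-].CC(=O)[O-].CC(=O)[O-].[Mn+3].O.O (an acetate oxygen becomes the C8 carbonyl oxygen)
Why: Oxidative free-radical polyene cyclisation of an unsaturated β-keto ester with a vinyl chloride terminator and an 8-phenylmenthyl ester, a known reaction class: trivalent manganese oxidises the chelated enolate to the electrophilic C4 radical, which adds to C5 of the (E)-C5=C10 alkene, and the tertiary C10 radical then adds to C9, the CH2 terminus of the chloroalkene; Cu(OAc)2 oxidises the α-chloro C8 radical to the chlorocarbenium ion, acetate capture gives the chloro acetate, and loss of acetyl chloride leaves the C8 ketone. Ring A closes 6-endo-trig, because C10 is fully substituted and an α-keto radical with a carbonyl in the tether disfavours 5-exo closure; ring B also closes 6-endo-trig, because the chlorine-bearing C8 is the hindered internal carbon. C5 and C10 are set together by anti addition across the (E)-alkene in a chair–chair array, which gives the trans fusion with C14 axial; C4 ends with the ester equatorial (4α) and is in any case under thermodynamic control as an enolisable β-keto ester. The absolute configuration comes from the auxiliary: its phenyl ring stacks over one face of the chelated enolate and radical, so C5 bonds to the open face, which for the (1S,2R,5S) auxiliary is the 5α-H,10β-methyl series. The step needs facial selectivity (auxiliary, Yb(OTf)3 chelation, low temperature), endo selectivity in both closures (substitution pattern of the chain) and closure of ring B faster than copper oxidation of the C10 radical (copper kept catalytic).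

Step 9
Reactants: 19 (+)-8-phenylmenthyl (4α,5α,10β)-10-methyl-3,8-dioxo-trans-decalin-4-carboxylate
Product: 21 (+)-8-phenylmenthyl (5α,10β)-10-methyl-8-oxo-3-(trifluoromethylsulfonyloxy)-Δ3-octalin-4-carboxylate, via sodium enolate 20 (not isolated)
Conditions: NaH (1.05 equiv), THF, 0 °C; PhNTf2, 0 °C → rt; aq. NH4Cl
Reagents that add atoms: N-phenylbis(trifluoromethanesulfonimide), O=S(=O)(N(c1ccccc1)S(=O)(=O)C(F)(F)F)C(F)(F)F
Why: Enol triflate formation: one equivalent of NaH deprotonates only the β-keto ester (far more acidic than the C8 ketone) and PhNTf2 sulfonylates the enolate oxygen, which removes the C4 stereocentre as planned.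

Step 10
Reactants: 21 (+)-8-phenylmenthyl (5α,10β)-10-methyl-8-oxo-3-(trifluoromethylsulfonyloxy)-Δ3-octalin-4-carboxylate
Product: 22 (+)-8-phenylmenthyl (5α,10β)-10-methyl-8-oxo-Δ3-octalin-4-carboxylate
Conditions: Pd(OAc)2 (5 mol %), PPh3 (10 mol %), HCO2H, Et3N, DMF, 60 °C
Reagents that add atoms: none
Why: Palladium-catalysed formate reduction of a vinyl triflate (oxidative addition to zerovalent palladium, formate exchange, decarboxylation, C–H reductive elimination) gives the C3=C4 enoate and leaves the C8 ketone alone.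

Step 11
Reactants: 22 (+)-8-phenylmenthyl (5α,10β)-10-methyl-8-oxo-Δ3-octalin-4-carboxylate
Product: 23 (5α,10β)-4-(hydroxymethyl)-10-methyl-Δ3-octalin-8-ol (C8 epimers)
Conditions: iBu2AlH (5 equiv), CH2Cl2, −78 °C → rt; aq. KNaC4H4O6
Reagents that add atoms: none
Why: Hydride reduction: iBu2AlH reduces the hindered enoate 1,2 to the C15 allylic alcohol and releases the auxiliary 12 for recovery; the C8 ketone is reduced as well, and its epimer mixture is of no consequence because C8 is re-oxidised.

Step 12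
Reactants: 23 (5α,10β)-4-(hydroxymethyl)-10-methyl-Δ3-octalin-8-ol (C8 epimers)
Product: 24 (5α,10β)-4-(tert-butyldiphenylsilyloxymethyl)-10-methyl-Δ3-octalin-8-ol (C8 epimers)
Conditions: TBDPSCl (1.05 equiv), imidazole, CH2Cl2, 0 °C
Reagents that add atoms: tert-butyl(chloro)diphenylsilane, CC(C)(C)[Si](Cl)(c1ccccc1)c1ccccc1
Why: Silyl protection: the bulky chlorosilane should silylate the primary allylic C15–OH much faster than the secondary ring hydroxyl.

Step 13
Reactants: 24 (5α,10β)-4-(tert-butyldiphenylsilyloxymethyl)-10-methyl-Δ3-octalin-8-ol (C8 epimers)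
Product: 25 (5α,10β)-4-(tert-butyldiphenylsilyloxymethyl)-10-methyl-Δ3-octalin-8-one
Conditions: Dess–Martin periodinane, CH2Cl2, rt
Reagents that add atoms: none
Why: Dess–Martin oxidation converts both C8 carbinol epimers to the single ketone under neutral conditions that the allylic silyl ether tolerates.

Step 14
Reactants: 25 (5α,10β)-4-(tert-butyldiphenylsilyloxymethyl)-10-methyl-Δ3-octalin-8-one; 26 methyl bromoacetate
Product: 29 methyl 2-[(5α,7β,10β)-4-(tert-butyldiphenylsilyloxymethyl)-10-methyl-8-oxo-Δ3-octalin-7-yl]acetate, via lithium Δ7-enolate 27 (not isolated), via 7α epimer 28 (not isolated)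
Conditions: LiN(iPr)2 (1.05 equiv), THF, −78 °C; 26, DMPU, −78 → −20 °C; then DBU (0.2 equiv), CH2Cl2, rt
Reagents that add atoms: none
Why: Regioselective ketone enolate alkylation: the base removes a C7 proton (C9 is neopentylic and a trans-fused ring prefers the C7=C8 enolate), SN2 attack on the bromoacetate occurs largely axially (7α), and DBU equilibration through the C8 enol then places the side chain equatorial, which sets C7 as 7β with 7α-H.

Step 15
Reactants: 29 methyl 2-[(5α,7β,10β)-4-(tert-butyldiphenylsilyloxymethyl)-10-methyl-8-oxo-Δ3-octalin-7-yl]acetate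
Product: 30 C8 p-toluenesulfonylhydrazone of 29
Conditions: TsNHNH2, MeOH, 50 °C
Reagents that add atoms: p-toluenesulfonyl hydrazide, Cc1ccc(cc1)S(=O)(=O)NN
Why: Hydrazone condensation at the only ketone; the NHTs group should lie anti to the branched C7, so the equatorial C7 substituent is not strained and the weakly nucleophilic sulfonamide nitrogen should not attack the ester.

Step 16
Reactants: 30 C8 p-toluenesulfonylhydrazone of 29
Product: 33 methyl 2-[(5α,7β,10β)-4-(tert-butyldiphenylsilyloxymethyl)-10-methyl-Δ3-octalin-7-yl]acetate, via N-boryl hydrazide 31 (not isolated), via C8 diazene 32 (not isolated)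
Conditions: catecholborane (2 equiv), CHCl3, 0 °C → rt; then NaOAc·3H2O, reflux
Reagents that add atoms: none
Why: Caglioti-type tosylhydrazone reduction: hydride adds to the C=N carbon, acetate then triggers loss of p-toluenesulfinate to give the diazene, which loses N2 to leave CH2 at C8; ester, alkene and silyl ether are inert and C7 is now fixed.

Step 17
Reactants: 33 methyl 2-[(5α,7β,10β)-4-(tert-butyldiphenylsilyloxymethyl)-10-methyl-Δ3-octalin-7-yl]acetate; 34 N,N-dimethylmethyleneiminium iodide (Eschenmoser's salt)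
Product: 36 methyl 3-(dimethylamino)-2-[(5α,7β,10β)-4-(tert-butyldiphenylsilyloxymethyl)-10-methyl-Δ3-octalin-7-yl]propanoate (C11 epimers), via lithium ester enolate 35 (not isolated)
Conditions: LiN(iPr)2 (1.2 equiv), THF, −78 °C; 34, −78 °C → rt
Reagents that add atoms: none
Why: Mannich reaction of the ester enolate with the preformed iminium salt installs C13 at C11; the new C11 centre is lost in the next step and C7, being β to the ester, cannot epimerise.

Step 18
Reactants: 36 methyl 3-(dimethylamino)-2-[(5α,7β,10β)-4-(tert-butyldiphenylsilyloxymethyl)-10-methyl-Δ3-octalin-7-yl]propanoate (C11 epimers)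
Product: 38 methyl 2-[(5α,7β,10β)-4-(tert-butyldiphenylsilyloxymethyl)-10-methyl-Δ3-octalin-7-yl]prop-2-enoate, via trimethylammonium iodide 37 (not isolated)
Conditions: MeI, MeOH, rt; then DBU, CH2Cl2, rt
Reagents that add atoms: none
Why: Quaternisation of the amine followed by E1cB elimination of trimethylamine from the β-ammonio ester gives the α-methylene ester.

Step 19
Reactants: 38 methyl 2-[(5α,7β,10β)-4-(tert-butyldiphenylsilyloxymethyl)-10-methyl-Δ3-octalin-7-yl]prop-2-enoate
Product: 39 methyl 2-[(5α,7β,10β)-4-(hydroxymethyl)-10-methyl-Δ3-octalin-7-yl]prop-2-enoate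
Conditions: Bu4NF, AcOH, THF, 0 °C → rt
Reagents that add atoms: none
Why: Fluoride desilylation, buffered with acetic acid so that the alkoxide does not add to the acrylate, frees the C15 allylic alcohol.

Step 20
Reactants: 39 methyl 2-[(5α,7β,10β)-4-(hydroxymethyl)-10-methyl-Δ3-octalin-7-yl]prop-2-enoate; 40 p-coumaric acid
Product: 41 methyl 2-[(2R,4aR,8aR)-8-({[(2E)-3-(4-hydroxyphenyl)prop-2-enoyl]oxy}methyl)-4a-methyl-1,2,3,4,4a,5,6,8a-octahydronaphthalen-2-yl]prop-2-enoate (target)
Conditions: PPh3, DIAD, THF, 0 °C → rt (betaine preformed)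
Reagents that add atoms: none
Why: Mitsunobu esterification: the carboxylic acid, far more acidic than the phenol, protonates the betaine, and its carboxylate displaces the alkoxyphosphonium at primary C15 by SN2, so the free phenol should need no protection and the (E)-cinnamate geometry is kept.

**Compound list**

1 | 2-chloroprop-2-en-1-ol | OCC(Cl)=C | starting material
2 | triethyl orthoacetate | CC(OCC)(OCC)OCC | starting material
3 | 2-chloro-3-(1,1-diethoxyethoxy)prop-1-ene (mixed orthoester) | CC(OCC)(OCC)OCC(Cl)=C | intermediate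
4 | 2-chloro-3-[(1-ethoxyethenyl)oxy]prop-1-ene (ketene acetal) | C=C(OCC)OCC(Cl)=C | intermediate
5 | ethyl 4-chloropent-4-enoate | CCOC(=O)CCC(Cl)=C | intermediate
6 | diisobutylaluminium hemiacetal of 5 | CCOC(CCC(Cl)=C)O[Al](CC(C)C)CC(C)C | intermediate
7 | 4-chloropent-4-enal | O=CCCC(Cl)=C | intermediate
8 | ethyl 2-(triphenylphosphoranylidene)propanoate | CCOC(=O)C(C)=P(c1ccccc1)(c1ccccc1)c1ccccc1 | starting material
9 | ethyl (2E)-6-chloro-2-methylhepta-2,6-dienoate | CCOC(=O)/C(C)=C/CCC(Cl)=C | intermediate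
10 | (2E)-6-chloro-2-methylhepta-2,6-dien-1-ol | OC/C(C)=C/CCC(Cl)=C | intermediate
11 | (2E)-1-bromo-6-chloro-2-methylhepta-2,6-diene | BrC/C(C)=C/CCC(Cl)=C | intermediate
12 | (+)-8-phenylmenthol = (1S,2R,5S)-5-methyl-2-(2-phenylpropan-2-yl)cyclohexan-1-ol | CC(C)(c1ccccc1)[C@H]1CC[C@H](C)C[C@@H]1O | starting material
13 | 2,2,6-trimethyl-4H-1,3-dioxin-4-one | CC1=CC(=O)OC(C)(C)O1 | starting material
14 | acetylketene (3-oxobut-1-en-1-one) | CC(=O)C=C=O | intermediate
15 | (1S,2R,5S)-5-methyl-2-(2-phenylpropan-2-yl)cyclohexyl 3-oxobutanoate | CC(C)(c1ccccc1)[C@H]1CC[C@H](C)C[C@@H]1OC(=O)CC(C)=O | intermediate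
16 | dilithium dienolate (dianion) of 15 | CC(C)(c1ccccc1)[C@H]1CC[C@H](C)C[C@@H]1OC([O-])=CC([O-])=C.[Li+].[Li+] | intermediate
17 | (1S,2R,5S)-5-methyl-2-(2-phenylpropan-2-yl)cyclohexyl (6E)-10-chloro-6-methyl-3-oxoundeca-6,10-dienoate | CC(C)(c1ccccc1)[C@H]1CC[C@H](C)C[C@@H]1OC(=O)CC(=O)CC/C(C)=C/CCC(Cl)=C | intermediate
18 | (+)-8-phenylmenthyl (4α,5α,10β)-8-acetoxy-8-chloro-10-methyl-3-oxo-trans-decalin-4-carboxylate (C8 epimers) | CC(C)(c1ccccc1)[C@H]1CC[C@H](C)C[C@@H]1OC(=O)[C@@H]2C(=O)CC[C@]3(C)CC(Cl)(OC(C)=O)CC[C@@H]23 | intermediate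
19 | (+)-8-phenylmenthyl (4α,5α,10β)-10-methyl-3,8-dioxo-trans-decalin-4-carboxylate | CC(C)(c1ccccc1)[C@H]1CC[C@H](C)C[C@@H]1OC(=O)[C@@H]2C(=O)CC[C@]3(C)CC(=O)CC[C@@H]23 | intermediate
20 | sodium C3 enolate of 19 | CC(C)(c1ccccc1)[C@H]1CC[C@H](C)C[C@@H]1OC(=O)C2=C([O-])CC[C@]3(C)CC(=O)CC[C@@H]23.[Na+] | intermediate
21 | (+)-8-phenylmenthyl (5α,10β)-10-methyl-8-oxo-3-(trifluoromethylsulfonyloxy)-Δ3-octalin-4-carboxylate | CC(C)(c1ccccc1)[C@H]1CC[C@H](C)C[C@@H]1OC(=O)C2=C(OS(=O)(=O)C(F)(F)F)CC[C@]3(C)CC(=O)CC[C@@H]23 | intermediate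
22 | (+)-8-phenylmenthyl (5α,10β)-10-methyl-8-oxo-Δ3-octalin-4-carboxylate | CC(C)(c1ccccc1)[C@H]1CC[C@H](C)C[C@@H]1OC(=O)C2=CCC[C@]3(C)CC(=O)CC[C@@H]23 | intermediate
23 | (5α,10β)-4-(hydroxymethyl)-10-methyl-Δ3-octalin-8-ol (C8 epimers) | OCC1=CCC[C@]2(C)CC(O)CC[C@@H]12 | intermediate
24 | (5α,10β)-4-(tert-butyldiphenylsilyloxymethyl)-10-methyl-Δ3-octalin-8-ol (C8 epimers) | CC(C)(C)[Si](c1ccccc1)(c1ccccc1)OCC1=CCC[C@]2(C)CC(O)CC[C@@H]12 | intermediate
25 | (5α,10β)-4-(tert-butyldiphenylsilyloxymethyl)-10-methyl-Δ3-octalin-8-one | CC(C)(C)[Si](c1ccccc1)(c1ccccc1)OCC1=CCC[C@]2(C)CC(=O)CC[C@@H]12 | intermediate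
26 | methyl bromoacetate | COC(=O)CBr | starting material
27 | lithium C7=C8 enolate of 25 | CC(C)(C)[Si](c1ccccc1)(c1ccccc1)OCC1=CCC[C@]2(C)CC([O-])=CC[C@@H]12.[Li+] | intermediate
28 | methyl 2-[(5α,7α,10β)-4-(tert-butyldiphenylsilyloxymethyl)-10-methyl-8-oxo-Δ3-octalin-7-yl]acetate (axial epimer) | CC(C)(C)[Si](c1ccccc1)(c1ccccc1)OCC1=CCC[C@]2(C)CC(=O)[C@H](CC(=O)OC)C[C@@H]12 | intermediate
29 | methyl 2-[(5α,7β,10β)-4-(tert-butyldiphenylsilyloxymethyl)-10-methyl-8-oxo-Δ3-octalin-7-yl]acetate | CC(C)(C)[Si](c1ccccc1)(c1ccccc1)OCC1=CCC[C@]2(C)CC(=O)[C@@H](CC(=O)OC)C[C@@H]12 | intermediate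
30 | C8 p-toluenesulfonylhydrazone of 29 | CC(C)(C)[Si](c1ccccc1)(c1ccccc1)OCC1=CCC[C@]2(C)CC(=NNS(=O)(=O)c3ccc(C)cc3)[C@@H](CC(=O)OC)C[C@@H]12 | intermediate
31 | C8 N-(1,3,2-benzodioxaborol-2-yl)-N'-tosylhydrazide from 30 | CC(C)(C)[Si](c1ccccc1)(c1ccccc1)OCC1=CCC[C@]2(C)CC(N(NS(=O)(=O)c3ccc(C)cc3)B3Oc4ccccc4O3)[C@@H](CC(=O)OC)C[C@@H]12 | intermediate
32 | C8 monoalkyl diazene | CC(C)(C)[Si](c1ccccc1)(c1ccccc1)OCC1=CCC[C@]2(C)CC(N=N)[C@@H](CC(=O)OC)C[C@@H]12 | intermediate
33 | methyl 2-[(5α,7β,10β)-4-(tert-butyldiphenylsilyloxymethyl)-10-methyl-Δ3-octalin-7-yl]acetate | CC(C)(C)[Si](c1ccccc1)(c1ccccc1)OCC1=CCC[C@]2(C)CC[C@@H](CC(=O)OC)C[C@@H]12 | intermediate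
34 | N,N-dimethylmethyleneiminium iodide (Eschenmoser's salt) | C=[N+](C)C.[I-] | starting material
35 | lithium ester enolate of 33 | CC(C)(C)[Si](c1ccccc1)(c1ccccc1)OCC1=CCC[C@]2(C)CC[C@@H](C=C([O-])OC)C[C@@H]12.[Li+] | intermediate
36 | methyl 3-(dimethylamino)-2-[(5α,7β,10β)-4-(tert-butyldiphenylsilyloxymethyl)-10-methyl-Δ3-octalin-7-yl]propanoate (C11 epimers) | CC(C)(C)[Si](c1ccccc1)(c1ccccc1)OCC1=CCC[C@]2(C)CC[C@@H](C(CN(C)C)C(=O)OC)C[C@@H]12 | intermediate
37 | trimethylammonium iodide of 36 | CC(C)(C)[Si](c1ccccc1)(c1ccccc1)OCC1=CCC[C@]2(C)CC[C@@H](C(C[N+](C)(C)C)C(=O)OC)C[C@@H]12.[I-] | intermediate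
38 | methyl 2-[(5α,7β,10β)-4-(tert-butyldiphenylsilyloxymethyl)-10-methyl-Δ3-octalin-7-yl]prop-2-enoate | CC(C)(C)[Si](c1ccccc1)(c1ccccc1)OCC1=CCC[C@]2(C)CC[C@@H](C(=C)C(=O)OC)C[C@@H]12 | intermediate
39 | methyl 2-[(5α,7β,10β)-4-(hydroxymethyl)-10-methyl-Δ3-octalin-7-yl]prop-2-enoate | OCC1=CCC[C@]2(C)CC[C@@H](C(=C)C(=O)OC)C[C@@H]12 | intermediate
40 | p-coumaric acid | OC(=O)/C=C/c1ccc(O)cc1 | starting material
41 | methyl 2-[(2R,4aR,8aR)-8-({[(2E)-3-(4-hydroxyphenyl)prop-2-enoyl]oxy}methyl)-4a-methyl-1,2,3,4,4a,5,6,8a-octahydronaphthalen-2-yl]prop-2-enoate (CNP0161949.1) | C=C(C(=O)OC)[C@@H]1CC[C@@]2(C)CCC=C(COC(=O)/C=C/c3ccc(O)cc3)[C@@H]2C1 | target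

**Step count and risk**

Total step count: 20.
Longest linear sequence: 19 steps (steps 1–5 and 7–20; step 6 is the side branch).

Three steps most likely to fail:

1. Step 8. The auxiliary may discriminate the two faces of the C4 radical poorly, so that the wrong decalin diastereomer forms in quantity. The fallback drops asymmetric induction in favour of a racemic bicyclisation followed by diastereomer separation; it sets out from 11 and comes back at 19. Methyl acetoacetate is γ-alkylated through its dianion (LiN(iPr)2, 2 equiv, THF, 0 °C) with 11 to give methyl (6E)-10-chloro-6-methyl-3-oxoundeca-6,10-dienoate F1. Oxidation of F1 with Mn(OAc)3·2H2O and Cu(OAc)2·H2O in AcOH should give the racemic trans-decalin methyl ester F2. DMAP-catalysed transesterification of F2 with 12 in toluene at reflux (methanol distilled off) then gives 19 together with the (+)-8-phenylmenthyl ester of the enantiomeric decalin F3, and the two are separated by chromatography or crystallisation.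

2. Step 14. Enolate equilibration by proton transfer from the product may cause loss of regiocontrol (C9 attack) and double alkylation. The fallback uses a neutral Stork enamine in place of the lithium enolate; it sets out from 25 and comes back at 29. Ketone 25 is condensed with pyrrolidine (TsOH cat., benzene, water removed azeotropically) to the C7=C8 pyrrolidine enamine F4. Alkylation of F4 with 26 in MeCN at reflux gives the C7-alkylated iminium bromide F5, which is hydrolysed with aqueous NaOAc–AcOH and equilibrated with DBU to 29.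

3. Step 16. Hydride transfer to the α-branched hydrazone may be slow, and elimination to an alkene or epimerisation at C7 may then compete. The fallback is a Mozingo reduction; it sets out from 29 and comes back at 33. Ketone 29 is converted with ethane-1,2-dithiol and BF3·OEt2 (CH2Cl2, 0 °C) into the 8,8-(ethylenedithio) ketal F6, which is desulfurised with Raney Ni (deactivated by brief reflux in acetone) in EtOH at rt.

**Further compounds**
F1 | step 8 | methyl (6E)-10-chloro-6-methyl-3-oxoundeca-6,10-dienoate | COC(=O)CC(=O)CC/C(C)=C/CCC(Cl)=C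
F2 | step 8 | methyl (4α,5α,10β)-10-methyl-3,8-dioxo-trans-decalin-4-carboxylate (racemate; one enantiomer drawn) | COC(=O)[C@@H]1C(=O)CC[C@]2(C)CC(=O)CC[C@@H]12
F3 | step 8 | (+)-8-phenylmenthyl ester of the enantiomeric (4β,5β,10α) trans-decalin dione | CC(C)(c1ccccc1)[C@H]1CC[C@H](C)C[C@@H]1OC(=O)[C@H]2C(=O)CC[C@@]3(C)CC(=O)CC[C@H]23
F4 | step 14 | C7=C8 pyrrolidine enamine of 25 | CC(C)(C)[Si](c1ccccc1)(c1ccccc1)OCC1=CCC[C@]2(C)CC(N3CCCC3)=CC[C@@H]12
F5 | step 14 | C7-(methoxycarbonylmethyl) pyrrolidinium iminium bromide (C7 epimers) | CC(C)(C)[Si](c1ccccc1)(c1ccccc1)OCC1=CCC[C@]2(C)CC(=[N+]3CCCC3)C(CC(=O)OC)C[C@@H]12.[Br-]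
F6 | step 16 | 8,8-(ethylenedithio) ketal of 29 | CC(C)(C)[Si](c1ccccc1)(c1ccccc1)OCC1=CCC[C@]2(C)CC3(SCCS3)[C@@H](CC(=O)OC)C[C@@H]12
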